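(Readings and results are calculated from invented constants; scatter was added.)

In each flask asked about, 0.10 M of starting material meets 0.150 M of reagent, more than the starting material, so starting material is the limiting reagent and I keep its books in per cent of the charge.

| flask | starting material | reagent | temperature | remark | time |
|---|---|---|---|---|---|
| delta | 0.10 M | 0.075 M | −15 °C | run made earlier |  |
| epsilon | 0.10 M | 0.30 M | 35 °C | run made earlier |  |
| eta | 0.20 M | 0.15 M | −15 °C | run made earlier |  |
| green | 0.10 M | 0.150 M | 50 °C |  | 40 h |
| violet | 0.10 M | 0.150 M | −10 °C |  | 40 h |
| amber | 0.10 M | 0.150 M | 80 °C |  | 40 h |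
| teal | 0.10 M | 0.150 M | 20 °C |  | 40 h |

| run | time / h | target / % | starting material / % |
|---|---|---|---|
| delta | 50.0 | 18.8 | 80.2 |
| delta | 96.0 | 27.6 | 70.7 |
| delta | 240 | 37.2 | 58.4 |
| delta | 600 | 39.7 | 52.7 |
| epsilon | 4.00 | 59.7 | 13.5 |
| epsilon | 8.00 | 52.5 | 10.0 |
| epsilon | 20.0 | 43.1 | 3.9 |
| epsilon | 48.0 | 35.4 | 2.9 |
| eta | 72.0 | 34.3 | 64.4 |
| eta | 192 | 39.1 | 55.9 |
| eta | 360 | 40.0 | 52.3 |
| eta | 600 | 39.6 | 46.7 |

(readings scatter by 0.5 percentage points)

- the best flask by amount of target, in percent of the starting material charged; "all alike" if 1.5 percentage points covers them all (green / violet / amber / teal / all alike)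
- amount of target at the end, in percent of the starting material charged, green
- amount of target at the end, in percent of the starting material charged, violet
- amount of target at the end, in percent of the starting material charged, amber
- amount of target at the end, in percent of the starting material charged, teal



1. Delta's books at 600 h read 39.7% target, 52.7% starting material and 7.60% unaccounted.

2. Counting one reagent per target, delta still holds 0.0353 M of reagent, yet its target only creeps. Eta's target is flat, 39.1% to 39.6%. I read a set point, with the step running both ways.

3. So I define the balance quotient Q, an apparent equilibrium constant: [target]·[partner]/([starting material]·[reagent]), taking the partner as a twin of target, one per target. Delta reads 0.847 and eta reads 0.949.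

4. Solved for the recipe of the four flasks, delta's Q gives a ceiling of 57.6% target. I assume Q holds when warm.

5. The unaccounted entry is 7.60% in cold delta, but in epsilon, warmer and with more reagent, it goes from 26.8% at 4.00 h to 61.7% at 48.0 h, more than in delta. So I expect the hot flasks to end well under the ceiling.

6. Eta needed 192 h to flatten, longer than the 40 h allowed, so I expect cold violet to fall short as well. My pick is teal.

The forecast also says teal, with green 43% (32% to 52%), violet 33% (29% to 37%), amber 29% (12% to 44%) and teal 51% (45% to 57%). Its ground differs from mine: “SM stalls well before the reagent should run out, so the reagent also dies by a parallel route”.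

The flasks give teal as best, with green 25.1%, violet 39.9%, amber 32.5% and teal 44.8%.

    starting material + reagent ⇌ target + by-product (K = 0.780, k = 2.10 /M/h, Ea = 62.0 kJ/mol, ΔH = 2.00 kJ/mol)
    starting material ⇌ dormant form (K = 22.0, k = 0.0230 /h, Ea = 101 kJ/mol, ΔH = 11.0 kJ/mol)
    starting material + by-product → side product (k = 0.450 /M/h, Ea = 80.0 kJ/mol)
    (constants at 20 °C)

The undoing of target + by-product into starting material + reagent is the main reason amber holds 32.5% of target and not the 79.2% it holds without that back step. The partner is the by-product, and it is no twin: green at 40.0 h holds 0.00619 M of it, less than its target of 0.0251 M. Green has 54.5% parked as dormant form and 1.50% free starting material, with 83.3% of its reagent left. Cold Q then gives 25.6% target, against the 25.1% green holds. The neighbour of green with 0.60 M of reagent has 0.996% starting material, 93.9% of its reagent and 0.0128 M by-product, so Q gives 37.1%, and that flask holds 36.7%.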